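The numbers in the tables are simulated for substances that don't exist, and the scatter is random.

In a one-step world you would follow one amount: the target made, as a fraction of the charge. Monday's run of this flask needs a second amount, and the ratio of the two tells you where the target stands.

- Monday's: starting material 1 M; reagent in the second phase 1 M; protic impurity 0.050 M; the very flask that is asked about, followed so far
- flask: starting material 1.0 M; reagent in the second phase 1.00 M; protic impurity 0.0500 M; time 3.0 d; volume of the second phase over the first 1.0
Monday's run (percent of the starting material charged)

| time / h | target / % | crystals / % |
|---|---|---|
| 1.50 | 1.1 | 0.3 |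
| 4.00 | 5.8 | 0 |
| 8.00 | 13.2 | 0.3 |
| 12.0 | 20.8 | 1.2 |
| 20.0 | 28.8 | 10.0 |
| 25.0 | 33.1 | 14.1 |
| 30.0 | 35.6 | 16.0 |

(scatter of a reading: 0.5 percentage points)
- for target the crystals are counted in
- in the second phase: reagent in the second phase; everything else is in the first
- charges count per volume of the first phase; a concentration in a rate is the amount of a species over the volume of its own phase; every rate counts per litre of the first phase
- as a solid, counted per litre of solution: crystals
- the numbers in the tables scatter with a standard deviation of 0.5 percentage points
- the earlier runs hold the two phases in the same ratio of volumes as the flask asked about
- how much target and crystals together there is at 3.0 d, in percent of the starting material charged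
- concentration of target in solution at 3.0 d, in percent of saturation

Take crystals from target in the last three readings. Their mean is the late dissolved share 19.1%, a reading of the target in solution late in Monday's run, as a fraction of the charge. Now divide total target by it:

at 8.00 h: ratio 0.690, crystals 0.3%, within the scatter
at 30.0 h: ratio 1.86, crystals 16.0%

My rule for this flask, taking the dissolved share to stay as Monday's late readings show it, is this: below a ratio of one, expect no crystals; above it, expect crystals equal to total target less the late dissolved share.

The forecast gives 49% in total and 101% of saturation: “Solution stays about saturated.”

This flask gives 43.4% and 103%.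

    reagent in the reaction phase ⇌ reagent in the second phase, rate k1*([reagent in the reaction phase] - [reagent in the second phase]/K1) per volume of the first phase (partition coefficient = 0.410, kL = 1.80 × 10⁻⁵ s⁻¹)
    crystals ⇌ target, rate k2*(cs2 - [target]) while solid is left; crystals form when [target] > cs2 (solubility = 0.160 M, k = 5.62 × 10⁻⁵ s⁻¹)
    starting material + reagent in the reaction phase → target (k = 1.89 × 10⁻⁵ L mol⁻¹ s⁻¹)
    starting material + protic impurity → quenched substrate (k = 5.26 × 10⁻⁵ L mol⁻¹ s⁻¹)
    reagent in the reaction phase + target → over-reacted product (k = 2.11 × 10⁻⁵ L mol⁻¹ s⁻¹)
    2 starting material → self-condensation product (k = 4.14 × 10⁻⁹ L mol⁻¹ s⁻¹)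

The ratio in this flask is 2.27, so the rule expects 24.3% as crystals, but the flask holds 26.9%. At 3.00 d dissolved target is made at 0.918 of the rate at which it is used up, and 16.5% of the charge stands dissolved, which is 103% of saturation.

With 0.40 M of starting material, the dissolved concentration of Monday's late readings gives a late dissolved share of 47.8%. That flask reaches 20.6% target, a ratio of 0.431, with crystals at 0%.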